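**Retrosynthetic overview**
1. Both pyrrole rings are closed last, in one operation, by double Cadogan N-insertion on 1,4-bis(4-chloro-2-nitrophenyl)-2,3-dimethoxybenzene. The two OMe groups block the other ortho positions, so only the [2,3-a] fusion can form.
2. The dimethoxyterphenyl comes from O-methylation of a 3,6-diaryl-2-methoxyphenol, which is the dehydrogenation product of a 3,6-diaryl-2-methoxycyclohex-2-enone.
3. The cyclohexenone is opened by a Robinson-type disconnection. An intramolecular aldol condensation closes a 1,5-diketone, and that diketone comes from the key intermolecular Michael addition of 1-aryl-3-methoxypropan-2-one to an aryl vinyl ketone. This bond joins the two chloronitroaryl halves.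
4. The donor comes from SNAr of methyl 4-methoxyacetoacetate on 4-chloro-1-fluoro-2-nitrobenzene, then decarboxylation. The acceptor comes from 4-chloro-2-nitrobenzoic acid via the methyl ketone (malonate acylation) and its Mannich salt, a latent vinyl ketone.
5. Ring order: the central carbocycle first, then the first pyrrole (carbazole stage), then the second pyrrole (indolocarbazole).

Assumption: the target has no stereocentre and is achiral, so no enantiomer has to be chosen. The stereocentres in 3, 18, 19 and 20 are racemic or transient and are erased by step 9.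

**Step 1**
Reactants: 1 4-chloro-1-fluoro-2-nitrobenzene; 2 methyl 4-methoxy-3-oxobutanoate
Product: 3 methyl 2-(4-chloro-2-nitrophenyl)-4-methoxy-3-oxobutanoate
Conditions: K2CO3 (2.5 equiv), DMF, 60 °C, 6 h; 1 M HCl work-up
Reagents that add atoms: none
Why: Nucleophilic aromatic substitution by addition–elimination: the soft enolate carbon of 2 attacks the C–F carbon, which is ortho to the nitro group, whereas the chlorine sits meta to the nitro group and is not activated, so only fluoride is displaced.

**Step 2**
Reactants: 3 methyl 2-(4-chloro-2-nitrophenyl)-4-methoxy-3-oxobutanoate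
Product: 5 1-(4-chloro-2-nitrophenyl)-3-methoxypropan-2-one, via beta-keto acid 4 (not isolated)
Conditions: AcOH–H2O–conc. H2SO4 (5:3:1), reflux, 5 h
Reagents that add atoms: none
Why: Acid-catalysed ester hydrolysis and decarboxylation of the resulting beta-keto acid (ketonic cleavage of an acetoacetic ester), run in acid so that no retro-Claisen loss of the methoxyacetyl group occurs, with the methyl ether, nitro group and aryl chloride all inert to hot aqueous acid.

**Step 3**
Reactants: 6 4-chloro-2-nitrobenzoic acid
Product: 7 4-chloro-2-nitrobenzoyl chloride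
Conditions: SOCl2 (1.5 equiv), DMF (cat.), toluene, 80 °C, 3 h; evaporate
Reagents that add atoms: thionyl chloride, O=S(Cl)Cl
Why: Standard DMF-catalysed conversion of a carboxylic acid into its acid chloride, driven by loss of gaseous SO2 and HCl, to which the nitro and chloro substituents are inert.

**Step 4**
Reactants: 7 4-chloro-2-nitrobenzoyl chloride; 8 diethyl malonate
Product: 9 diethyl 2-(4-chloro-2-nitrobenzoyl)malonate
Conditions: MgCl2 (1.1 equiv), Et3N (2.5 equiv), MeCN, 0 °C to rt, 3 h; 1 M HCl work-up
Reagents that add atoms: none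
Why: Claisen-type C-acylation of a malonate under soft enolisation: MgCl2 and Et3N form the chelated magnesium enolate, which is acylated on carbon, and the more acidic product is held as its magnesium chelate so that O-acylation and double acylation are suppressed.

**Step 5**
Reactants: 9 diethyl 2-(4-chloro-2-nitrobenzoyl)malonate
Product: 12 1-(4-chloro-2-nitrophenyl)ethan-1-one, via aroylmalonic acid 10 (not isolated), via aroylacetic acid 11 (not isolated)
Conditions: AcOH–H2O–conc. H2SO4 (5:3:1), reflux, 5 h
Reagents that add atoms: none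
Why: Acidic hydrolysis of both esters followed by two successive decarboxylations of beta-keto acids, the classical malonate route to ortho-nitroacetophenones, which avoids organometallic reagents that are incompatible with the nitro group.

**Step 6**
Reactants: 12 1-(4-chloro-2-nitrophenyl)ethan-1-one; 13 paraformaldehyde (1.5 equiv); 14 dimethylamine hydrochloride (1.3 equiv)
Product: 16 1-(4-chloro-2-nitrophenyl)-3-(dimethylamino)propan-1-one hydrochloride, via dimethylmethyleneiminium chloride 15 (not isolated)
Conditions: conc. HCl (cat.), EtOH, reflux, 16 h; crystallise from acetone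
Reagents that add atoms: none
Why: Mannich reaction: the acid-catalysed enol of methyl ketone 12 is aminomethylated by iminium salt 15, and the product separates as its hydrochloride, which stops a second aminomethylation and stores the polymerisation-prone vinyl ketone in latent form.

**Step 7 (key step)**
Reactants: 5 1-(4-chloro-2-nitrophenyl)-3-methoxypropan-2-one (1.1 equiv); 16 1-(4-chloro-2-nitrophenyl)-3-(dimethylamino)propan-1-one hydrochloride
Product: 18 rac-1,4-bis(4-chloro-2-nitrophenyl)-6-methoxyhexane-1,5-dione, via aryl vinyl ketone 17 (not isolated)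
Conditions: K2CO3 (2.2 equiv), MeCN, 60 °C, N2, 12 h
Reagents that add atoms: none
Why: Intermolecular Michael addition: K2CO3 releases vinyl ketone 17 slowly by E1cB loss of dimethylamine and deprotonates the CH2 of 5 that is doubly activated by the ketone and the ortho-nitroaryl group, and this soft carbanion adds 1,4 to the unhindered enone terminus to forge the C–C bond that unites the two aryl halves, the single new stereocentre being formed as a racemate that is erased in step 9.

**Step 8**
Reactants: 18 rac-1,4-bis(4-chloro-2-nitrophenyl)-6-methoxyhexane-1,5-dione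
Product: 20 rac-3,6-bis(4-chloro-2-nitrophenyl)-2-methoxycyclohex-2-en-1-one, via ketol 19 (not isolated)
Conditions: KOH (0.5 equiv), MeOH–THF (2:1), N2, 55 °C, 12 h; AcOH quench
Reagents that add atoms: none
Why: Intramolecular aldol condensation, the second half of a Robinson annulation: among all enolate–carbonyl pairings only attack of the CH2OMe carbon on the electron-poor aroyl ketone gives a six-membered ring (the others would give four-membered rings), the enolates equilibrate freely in the protic medium, and E1cB dehydration of ketol 19 to the conjugated enone makes the closure irreversible, the carbinol and methoxy stereocentres of 19 being lost and C6 of 20 remaining racemic.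

**Step 9**
Reactants: 20 rac-3,6-bis(4-chloro-2-nitrophenyl)-2-methoxycyclohex-2-en-1-one
Product: 21 3,6-bis(4-chloro-2-nitrophenyl)-2-methoxyphenol
Conditions: DDQ (1.2 equiv), TsOH·H2O (10 mol %), 1,4-dioxane, 100 °C, 8 h
Reagents that add atoms: none
Why: Dehydrogenative aromatisation: DDQ abstracts hydride from the acid-equilibrated enol form of 20, whose formation is easy because C6–H is benzylic and alpha to the ketone, and loss of a proton gives the aromatic phenol, which removes the last stereocentre.

**Step 10**
Reactants: 21 3,6-bis(4-chloro-2-nitrophenyl)-2-methoxyphenol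
Product: 22 1,4-bis(4-chloro-2-nitrophenyl)-2,3-dimethoxybenzene
Conditions: MeI (2 equiv), K2CO3 (2 equiv), DMF, 40 °C, 6 h
Reagents that add atoms: iodomethane, CI
Why: Williamson-type O-methylation (SN2) of the phenoxide, the only acidic site in 21, with nothing else in the molecule able to react with MeI and K2CO3.

**Step 11**
Reactants: 22 1,4-bis(4-chloro-2-nitrophenyl)-2,3-dimethoxybenzene
Product: 24 borregomycin E (2,9-dichloro-5,6-dimethoxy-11,12-dihydroindolo[2,3-a]carbazole), via nitroarylcarbazole 23 (not isolated)
Conditions: PPh3 (5 equiv), o-dichlorobenzene, 180 °C, N2, 18 h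
Reagents that add atoms: none
Why: Double Cadogan reductive cyclisation: PPh3 deoxygenates each nitro group to a nitrene equivalent that inserts into the only free ortho C–H of the central ring (the other ortho carbon carries OMe), so the first closure gives carbazole 23 and the second can only close at its C1, which fixes the [2,3-a] fusion with the two N–H groups on adjacent carbons and leaves each chlorine para to the former biaryl carbon, that is at C2 and C9, while aryl chlorides and methyl ethers are inert to PPh3.

**Compound list**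
1 | 4-chloro-1-fluoro-2-nitrobenzene | O=[N+]([O-])c1cc(Cl)ccc1F | starting material
2 | methyl 4-methoxy-3-oxobutanoate (methyl 4-methoxyacetoacetate) | COCC(=O)CC(=O)OC | starting material
3 | methyl 2-(4-chloro-2-nitrophenyl)-4-methoxy-3-oxobutanoate (racemic, largely enolised) | COCC(=O)C(C(=O)OC)c1ccc(Cl)cc1[N+](=O)[O-] | intermediate
4 | 2-(4-chloro-2-nitrophenyl)-4-methoxy-3-oxobutanoic acid | COCC(=O)C(C(=O)O)c1ccc(Cl)cc1[N+](=O)[O-] | intermediate (not isolated)
5 | 1-(4-chloro-2-nitrophenyl)-3-methoxypropan-2-one | COCC(=O)Cc1ccc(Cl)cc1[N+](=O)[O-] | intermediate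
6 | 4-chloro-2-nitrobenzoic acid | OC(=O)c1ccc(Cl)cc1[N+](=O)[O-] | starting material
7 | 4-chloro-2-nitrobenzoyl chloride | ClC(=O)c1ccc(Cl)cc1[N+](=O)[O-] | intermediate
8 | diethyl malonate | CCOC(=O)CC(=O)OCC | starting material
9 | diethyl 2-(4-chloro-2-nitrobenzoyl)malonate | CCOC(=O)C(C(=O)OCC)C(=O)c1ccc(Cl)cc1[N+](=O)[O-] | intermediate
10 | 2-(4-chloro-2-nitrobenzoyl)malonic acid | OC(=O)C(C(=O)O)C(=O)c1ccc(Cl)cc1[N+](=O)[O-] | intermediate (not isolated)
11 | 3-(4-chloro-2-nitrophenyl)-3-oxopropanoic acid | OC(=O)CC(=O)c1ccc(Cl)cc1[N+](=O)[O-] | intermediate (not isolated)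
12 | 1-(4-chloro-2-nitrophenyl)ethan-1-one | CC(=O)c1ccc(Cl)cc1[N+](=O)[O-] | intermediate
13 | paraformaldehyde (drawn as formaldehyde) | C=O | starting material
14 | dimethylamine hydrochloride | CNC.Cl | starting material
15 | N,N-dimethylmethyleneiminium chloride | C=[N+](C)C.[Cl-] | intermediate (not isolated)
16 | 1-(4-chloro-2-nitrophenyl)-3-(dimethylamino)propan-1-one hydrochloride | CN(C)CCC(=O)c1ccc(Cl)cc1[N+](=O)[O-].Cl | intermediate
17 | 1-(4-chloro-2-nitrophenyl)prop-2-en-1-one | C=CC(=O)c1ccc(Cl)cc1[N+](=O)[O-] | intermediate (not isolated)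
18 | rac-1,4-bis(4-chloro-2-nitrophenyl)-6-methoxyhexane-1,5-dione | COCC(=O)C(CCC(=O)c1ccc(Cl)cc1[N+](=O)[O-])c1ccc(Cl)cc1[N+](=O)[O-] | intermediate
19 | 3,6-bis(4-chloro-2-nitrophenyl)-3-hydroxy-2-methoxycyclohexan-1-one (diastereomer mixture, racemic) | COC1C(=O)C(CCC1(O)c1ccc(Cl)cc1[N+](=O)[O-])c1ccc(Cl)cc1[N+](=O)[O-] | intermediate (not isolated)
20 | rac-3,6-bis(4-chloro-2-nitrophenyl)-2-methoxycyclohex-2-en-1-one | COC1=C(CCC(C1=O)c1ccc(Cl)cc1[N+](=O)[O-])c1ccc(Cl)cc1[N+](=O)[O-] | intermediate
21 | 3,6-bis(4-chloro-2-nitrophenyl)-2-methoxyphenol | COc1c(O)c(ccc1-c1ccc(Cl)cc1[N+](=O)[O-])-c1ccc(Cl)cc1[N+](=O)[O-] | intermediate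
22 | 1,4-bis(4-chloro-2-nitrophenyl)-2,3-dimethoxybenzene | COc1c(OC)c(ccc1-c1ccc(Cl)cc1[N+](=O)[O-])-c1ccc(Cl)cc1[N+](=O)[O-] | intermediate
23 | 7-chloro-2-(4-chloro-2-nitrophenyl)-3,4-dimethoxy-9H-carbazole | COc1c(OC)c2c3ccc(Cl)cc3[nH]c2cc1-c1ccc(Cl)cc1[N+](=O)[O-] | intermediate (not isolated)
24 | borregomycin E, 2,9-dichloro-5,6-dimethoxy-11,12-dihydroindolo[2,3-a]carbazole (achiral) | COc1c(OC)c2c3ccc(Cl)cc3[nH]c2c2[nH]c3cc(Cl)ccc3c12 | target

**Totals**
Total step count: 11.
Longest linear sequence: 9 steps (steps 3 to 11, from 6 to 24). The donor branch (steps 1 and 2) joins at step 7.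

**Three steps most likely to fail, each with a fallback**

Step 8 (ring closure). The benzylic C–H of 18 is far more acidic than its CH2OMe group. The productive enolate is therefore a minor species, and slow conversion or retro-Michael cleavage may win.

The fallback postpones the decarboxylation. It sets out from keto ester 3 and Mannich salt 16 (K2CO3, MeCN, 60 °C, again through 17). This gives methyl 2,5-bis(4-chloro-2-nitrophenyl)-2-(methoxyacetyl)-5-oxopentanoate F1, which has no acidic benzylic hydrogen left. DBU in toluene at 90 °C is non-nucleophilic, so no retro-Claisen cleavage occurs. It closes the ring through methyl 1,4-bis(4-chloro-2-nitrophenyl)-4-hydroxy-3-methoxy-2-oxocyclohexane-1-carboxylate F2 to methyl 1,4-bis(4-chloro-2-nitrophenyl)-3-methoxy-2-oxocyclohex-3-ene-1-carboxylate F3. Krapcho demethoxycarbonylation (LiCl, wet DMSO, 130 °C) comes back to the route at 20.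

Step 9 (aromatisation). The electron-poor aryl groups may slow hydride transfer to DDQ, and excess DDQ may over-oxidise the guaiacol-type phenol.

The fallback sets out from 20 and replaces hydride abstraction by ionic halogenation–elimination at the acidic C6–H. NBS (1.0 equiv) with NH4OAc (cat.) in CH2Cl2 at 0 °C gives 6-bromo-3,6-bis(4-chloro-2-nitrophenyl)-2-methoxycyclohex-2-en-1-one F4. Li2CO3 and LiBr in DMF at 100 °C then remove HBr, and tautomerisation comes back to the route at 21. No brominating agent is present once the phenol exists, so ring bromination is avoided.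

Step 11 (double Cadogan). Two high-temperature deoxygenations in one flask may stop at 23 or give tar. Attack at the OMe-bearing ortho carbon is a possible side path.

The fallback sets out from 22 and generates the nitrenes from azides instead.
- Fe powder and NH4Cl in EtOH–H2O at 80 °C give 1,4-bis(2-amino-4-chlorophenyl)-2,3-dimethoxybenzene F5.
- NaNO2 in aqueous HCl–AcOH at 0 °C gives 2,2'-(2,3-dimethoxy-1,4-phenylene)bis(5-chlorobenzenediazonium) dichloride F6.
- NaN3 converts this into 1,4-bis(2-azido-4-chlorophenyl)-2,3-dimethoxybenzene F7.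
- Thermolysis in o-dichlorobenzene at 180 °C proceeds through 2-(2-azido-4-chlorophenyl)-7-chloro-3,4-dimethoxy-9H-carbazole F8 and comes back to the route at 24.

**Further compounds**
F1 | step 8 | methyl 2,5-bis(4-chloro-2-nitrophenyl)-2-(methoxyacetyl)-5-oxopentanoate (racemic) | COCC(=O)C(CCC(=O)c1ccc(Cl)cc1[N+](=O)[O-])(C(=O)OC)c1ccc(Cl)cc1[N+](=O)[O-]
F2 | step 8 | methyl 1,4-bis(4-chloro-2-nitrophenyl)-4-hydroxy-3-methoxy-2-oxocyclohexane-1-carboxylate (diastereomer mixture, racemic) | COC1C(=O)C(CCC1(O)c1ccc(Cl)cc1[N+](=O)[O-])(C(=O)OC)c1ccc(Cl)cc1[N+](=O)[O-]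
F3 | step 8 | methyl 1,4-bis(4-chloro-2-nitrophenyl)-3-methoxy-2-oxocyclohex-3-ene-1-carboxylate (racemic) | COC1=C(CCC(C1=O)(C(=O)OC)c1ccc(Cl)cc1[N+](=O)[O-])c1ccc(Cl)cc1[N+](=O)[O-]
F4 | step 9 | 6-bromo-3,6-bis(4-chloro-2-nitrophenyl)-2-methoxycyclohex-2-en-1-one (racemic) | COC1=C(CCC(Br)(C1=O)c1ccc(Cl)cc1[N+](=O)[O-])c1ccc(Cl)cc1[N+](=O)[O-]
F5 | step 11 | 1,4-bis(2-amino-4-chlorophenyl)-2,3-dimethoxybenzene | COc1c(OC)c(ccc1-c1ccc(Cl)cc1N)-c1ccc(Cl)cc1N
F6 | step 11 | 2,2'-(2,3-dimethoxy-1,4-phenylene)bis(5-chlorobenzenediazonium) dichloride | COc1c(OC)c(ccc1-c1ccc(Cl)cc1[N+]#N)-c1ccc(Cl)cc1[N+]#N.[Cl-].[Cl-]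
F7 | step 11 | 1,4-bis(2-azido-4-chlorophenyl)-2,3-dimethoxybenzene | COc1c(OC)c(ccc1-c1ccc(Cl)cc1N=[N+]=[N-])-c1ccc(Cl)cc1N=[N+]=[N-]
F8 | step 11 | 2-(2-azido-4-chlorophenyl)-7-chloro-3,4-dimethoxy-9H-carbazole | COc1c(OC)c2c3ccc(Cl)cc3[nH]c2cc1-c1ccc(Cl)cc1N=[N+]=[N-]
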